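**Plan**

- Retrosynthesis: the three aryl ester C–O bonds are cut one at a time (O5, then O3, then O4), with C3–H (back to a C3 ketone) cut between the last two; then the C1–O and C4–O bonds together; then the C1–C2 ring bond (aldol); then C1–CO2Bn, C6–C1 and C3–C4 (dithiane alkylations around a three-carbon epoxide unit).
- Enabling feature: the tertiary hydroxyl on C1 and the ester oxygen on C4 lie cis and 1,4 across the cyclohexane ring, exactly where the two ends of the peroxide bridge of a 2,3-dioxabicyclo[2.2.2]octene sit.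
- Forward: the C7 chain is joined by two dithiane epoxide openings and one acylation; the carbocycle closes by a six-ring aldol and is dehydrated; singlet oxygen adds the dioxane bridge, which is then reduced open.
- Stereochemistry: C5 comes from (S)-epichlorohydrin; C1 and C4 from suprafacial O2 addition anti to the C5 silyloxy group; C3 from equatorial hydride attack on the C3 ketone.
- End game: each secondary hydroxyl is esterified with 3,4,5-tris(benzyloxy)benzoyl chloride as it is unveiled (O4 on the ketol, O3 after reduction, O5 after desilylation), so the central O4 ester is placed before its neighbours crowd it; one hydrogenolysis then removes all ten benzyl groups.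

Key step: step 7

Remark: the target SMILES encodes 3,4,5-tri-O-galloyl-(−)-quinic acid (O1, O3 and O4 on one ring face; O5 and the carboxyl on the other). Quinic acid numbering is used for all cyclic compounds. TBS = tert-butyldimethylsilyl, TMS = trimethylsilyl, Bn = benzyl. Compounds 6 and 22 are taken as purchased.

**Step 1**
Reactants: 1 (S)-epichlorohydrin; 2 2-methyl-1,3-dithiane
Product: 5 (S)-2-methyl-2-(oxiran-2-ylmethyl)-1,3-dithiane, via 2-lithio-2-methyl-1,3-dithiane 3 (not isolated), via lithium chlorohydrin alkoxide 4 (not isolated)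
Conditions: n-BuLi, THF, −30 °C; then 1, −78 °C to rt
Reagents that add atoms: none
Why: Corey–Seebach alkylation in which the dithiane anion should open the epoxide at its CH2 carbon (SN2) and the alkoxide then displaces chloride (3-exo-tet Williamson closure), so no bond to the stereocentre is broken and its configuration is kept.

**Step 2**
Reactants: 5 (S)-2-methyl-2-(oxiran-2-ylmethyl)-1,3-dithiane; 6 2-(tert-butyldimethylsilyl)-1,3-dithiane; 7 benzyl chloroformate
Product: 11 benzyl 2-[(S)-2-(tert-butyldimethylsilyloxy)-3-(2-methyl-1,3-dithian-2-yl)propyl]-1,3-dithiane-2-carboxylate, via 2-lithio-2-silyl-1,3-dithiane 8 (not isolated), via lithium alkoxide adduct 9 (not isolated), via Brook-shifted 2-lithiodithiane 10 (not isolated)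
Conditions: t-BuLi, Et2O, −78 to −45 °C; 5, −78 to −25 °C; HMPA/THF, −78 °C; then 7, −78 °C
Reagents that add atoms: none
Why: Anion relay coupling in which the silyl dithiane anion opens the epoxide at CH2, HMPA triggers the 1,4-Brook rearrangement that silylates the oxygen and moves the charge to the dithiane carbon, and that carbanion is C-acylated by the chloroformate (Corey–Seebach acylation), the carbinol centre being untouched.

**Step 3**
Reactants: 11 benzyl 2-[(S)-2-(tert-butyldimethylsilyloxy)-3-(2-methyl-1,3-dithian-2-yl)propyl]-1,3-dithiane-2-carboxylate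
Product: 12 benzyl (S)-4-(tert-butyldimethylsilyloxy)-2,6-dioxoheptanoate
Conditions: NBS (6 equiv), 2,6-lutidine, acetone/H2O (9:1), −20 to 0 °C
Reagents that add atoms: water, O
Why: Oxidative dithioacetal hydrolysis is established for both dialkyl and 2-alkoxycarbonyl dithianes, and the cold, buffered medium should spare the silyl ether and the benzyl ester.

**Step 4**
Reactants: 12 benzyl (S)-4-(tert-butyldimethylsilyloxy)-2,6-dioxoheptanoate
Product: 13 benzyl (5R)-5-(tert-butyldimethylsilyloxy)-1-hydroxy-3-oxocyclohexane-1-carboxylate (both C1 epimers)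
Conditions: L-proline (30 mol %), DMSO, rt
Reagents that add atoms: none
Why: Enamine-catalysed intramolecular aldol addition (Hajos–Parrish type, 6-enolendo-exo-trig) of the methyl ketone to the highly electrophilic α-keto ester carbonyl is the only closure that gives an unstrained ring, and the C1 centre need not be controlled because step 5 removes it.

**Step 5**
Reactants: 13 benzyl (5R)-5-(tert-butyldimethylsilyloxy)-1-hydroxy-3-oxocyclohexane-1-carboxylate
Product: 15 benzyl (R)-5-(tert-butyldimethylsilyloxy)-3-oxocyclohex-1-ene-1-carboxylate, via tertiary mesylate 14 (not isolated)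
Conditions: MsCl, Et3N, CH2Cl2, −20 to 0 °C
Reagents that add atoms: none
Why: Mesylation through sulfene followed by E1cB elimination via the C2 enolate should give the enone conjugated to both carbonyls, the mesylate leaving far more readily than the C5 silyloxy group at this temperature.

**Step 6**
Reactants: 15 benzyl (R)-5-(tert-butyldimethylsilyloxy)-3-oxocyclohex-1-ene-1-carboxylate
Product: 17 benzyl (R)-5-(tert-butyldimethylsilyloxy)-3-(trimethylsilyloxy)cyclohexa-1,3-diene-1-carboxylate, via lithium cross-conjugated enolate 16 (not isolated)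
Conditions: Me3SiCl, then LiN(i-Pr)2, THF, −78 °C (in situ quench); pentane, filtration under Ar; used at once
Reagents that add atoms: chlorotrimethylsilane, C[Si](C)(C)Cl
Why: Kinetic α′-deprotonation of an enone at C4 by a lithium amide with immediate O-silylation is the standard route to 2-silyloxy-1,3-dienes, and trapping at −78 °C should outrun both β-elimination of the C5 silyloxy group and deprotonation at C6.

**Step 7**
Reactants: 17 benzyl (R)-5-(tert-butyldimethylsilyloxy)-3-(trimethylsilyloxy)cyclohexa-1,3-diene-1-carboxylate; 18 dioxygen (as singlet oxygen)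
Product: 19 benzyl (1R,4S,8R)-8-(tert-butyldimethylsilyloxy)-5-(trimethylsilyloxy)-2,3-dioxabicyclo[2.2.2]oct-5-ene-1-carboxylate (peroxide bridge from quinate C1 to C4, anti to the C5 silyloxy group)
Conditions: O2, tetraphenylporphyrin (1 mol %), hν (visible), CH2Cl2, −78 °C; solution used cold
Reagents that add atoms: none
Why: Sensitised singlet oxygen should add to the ring-locked s-cis diene in a suprafacial [4+2] hetero-Diels–Alder cycloaddition, bonding first at the electron-rich C4 of the silyl enol ether and closing at C1. The closest known reactions are the photooxygenations of cyclohexa-1,3-dienes and of 2-silyloxy-1,3-dienes to 2,3-dioxabicyclo[2.2.2]oct-5-enes. The one new ring, the six-membered 1,2-dioxane spanning C1 and C4, closes by cycloaddition with both C–O bonds formed on the same face. C1 and C4 are therefore set together, their cis relation by suprafaciality and their absolute sense by the C5 stereocentre, whose bulky silyloxy group shields one face so that oxygen enters anti to it. The step needs facial selectivity and [4+2] rather than ene or silyl-transfer reactivity; the non-hydrogen-bonding silyl ether secures the first, and the cisoid geometry, the donor enol ether offsetting the ester, and the low temperature in a non-polar solvent secure the second.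

**Step 8**
Reactants: 19 benzyl (1R,4S,8R)-8-(tert-butyldimethylsilyloxy)-5-(trimethylsilyloxy)-2,3-dioxabicyclo[2.2.2]oct-5-ene-1-carboxylate
Product: 21 benzyl (1R,4S,5R)-5-(tert-butyldimethylsilyloxy)-1,4-dihydroxy-3-oxocyclohexane-1-carboxylate, via cis-1,4-diol silyl enol ether 20 (not isolated)
Conditions: thiourea (2.5 equiv), MeOH/CH2Cl2, −78 °C to rt; then AcOH (cat.), 0 °C
Reagents that add atoms: none
Why: Thiourea reduction of bicyclic endoperoxides cleaves only the O–O bond, so O1 and O4 keep their cis relation, and acidified methanol then protonates the silyl enol ether at C2 (enol ether solvolysis) to free the C3 ketone without base that could dehydrate the β-hydroxy ketone.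

**Step 9**
Reactants: 21 benzyl (1R,4S,5R)-5-(tert-butyldimethylsilyloxy)-1,4-dihydroxy-3-oxocyclohexane-1-carboxylate; 22 3,4,5-tris(benzyloxy)benzoyl chloride
Product: 23 benzyl (1R,4S,5R)-5-(tert-butyldimethylsilyloxy)-1-hydroxy-3-oxo-4-[3,4,5-tris(benzyloxy)benzoyloxy]cyclohexane-1-carboxylate
Conditions: 22 (1.2 equiv), pyridine, DMAP (5 mol %), CH2Cl2, −20 to 0 °C
Reagents that add atoms: none
Why: DMAP-catalysed acylation should esterify O4, the only secondary hydroxyl present and still flanked by the flat C3 carbonyl, while the tertiary C1 hydroxyl (hindered and deactivated by the geminal ester) stays free and the weak amine base at low temperature should not enolise the ketone towards loss of the C1 hydroxyl or the C5 silyloxy group.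

**Step 10**
Reactants: 23 benzyl (1R,4S,5R)-5-(tert-butyldimethylsilyloxy)-1-hydroxy-3-oxo-4-[3,4,5-tris(benzyloxy)benzoyloxy]cyclohexane-1-carboxylate
Product: 24 benzyl (1S,3R,4R,5R)-5-(tert-butyldimethylsilyloxy)-1,3-dihydroxy-4-[3,4,5-tris(benzyloxy)benzoyloxy]cyclohexane-1-carboxylate (1-OH, 3-OH and the O4 ester on one face, 5-OTBS on the other)
Conditions: LiBH(s-Bu)3 (2.2 equiv), THF, −78 °C; then AcOH, −78 °C
Reagents that add atoms: none
Why: Steric approach control, in which the bulky trialkylborohydride should attack the cyclohexanone equatorially (the axial path is also blocked by the axial C1 oxygen) to give the axial C3 alcohol cis to O4 and O1, while the aryl and benzyl esters survive at −78 °C and the cold acidic quench protonates the C3 alkoxide before it can attack the neighbouring O4 ester.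

**Step 11**
Reactants: 24 benzyl (1S,3R,4R,5R)-5-(tert-butyldimethylsilyloxy)-1,3-dihydroxy-4-[3,4,5-tris(benzyloxy)benzoyloxy]cyclohexane-1-carboxylate; 22 3,4,5-tris(benzyloxy)benzoyl chloride
Product: 25 benzyl (1S,3R,4R,5R)-5-(tert-butyldimethylsilyloxy)-1-hydroxy-3,4-bis[3,4,5-tris(benzyloxy)benzoyloxy]cyclohexane-1-carboxylate
Conditions: 22 (1.5 equiv), pyridine, DMAP (0.2 equiv), CH2Cl2, 0 °C to rt
Reagents that add atoms: none
Why: DMAP-catalysed acylation of the axial C3 hydroxyl, again the only secondary hydroxyl present, should give the 3,4-diester with the tertiary C1 hydroxyl left free, and any O4-to-O3 acyl shift during step 10 would converge on the same product.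

**Step 12**
Reactants: 25 benzyl (1S,3R,4R,5R)-5-(tert-butyldimethylsilyloxy)-1-hydroxy-3,4-bis[3,4,5-tris(benzyloxy)benzoyloxy]cyclohexane-1-carboxylate
Product: 26 benzyl (1R,3R,4S,5R)-1,5-dihydroxy-3,4-bis[3,4,5-tris(benzyloxy)benzoyloxy]cyclohexane-1-carboxylate
Conditions: HF·pyridine, THF/pyridine, 0 °C to rt
Reagents that add atoms: none
Why: Acidic fluoride desilylation removes the secondary silyl ether without base, so neither acyl migration nor lactonisation onto the benzyl ester is expected and the aryl esters are untouched.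

**Step 13**
Reactants: 26 benzyl (1R,3R,4S,5R)-1,5-dihydroxy-3,4-bis[3,4,5-tris(benzyloxy)benzoyloxy]cyclohexane-1-carboxylate; 22 3,4,5-tris(benzyloxy)benzoyl chloride
Product: 27 benzyl 3,4,5-tris-O-[3,4,5-tris(benzyloxy)benzoyl]-(−)-quinate (1-OH free)
Conditions: 22 (1.5 equiv), pyridine, DMAP (0.2 equiv), CH2Cl2, 0 °C to rt
Reagents that add atoms: none
Why: DMAP-catalysed acylation of the equatorial C5 hydroxyl, the last secondary hydroxyl, completes the triester, and it should outpace lactonisation of O5 onto the benzyl ester, which would need a ring flip to the chair with the ester and O5 axial.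

**Step 14**
Reactants: 27 benzyl 3,4,5-tris-O-[3,4,5-tris(benzyloxy)benzoyl]-(−)-quinate
Product: 28 3,4,5-tri-O-galloyl-(−)-quinic acid (CNP0148451.1)
Conditions: H2 (1 atm), Pd/C (10% Pd on carbon), THF/MeOH, rt
Reagents that add atoms: none
Why: Catalytic hydrogenolysis cleaves the benzyl ester and all nine benzyl ethers in one operation and leaves the aryl esters and the stereocentres untouched.

**Compound list**

1 | (S)-epichlorohydrin | ClC[C@@H]1CO1 | starting material
2 | 2-methyl-1,3-dithiane | CC1SCCCS1 | starting material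
3 | 2-lithio-2-methyl-1,3-dithiane | [Li]C1(C)SCCCS1 | intermediate (not isolated)
4 | lithium (S)-1-chloro-3-(2-methyl-1,3-dithian-2-yl)propan-2-olate | ClC[C@@H]([O-])CC1(C)SCCCS1.[Li+] | intermediate (not isolated)
5 | (S)-2-methyl-2-(oxiran-2-ylmethyl)-1,3-dithiane | CC1(C[C@H]2CO2)SCCCS1 | intermediate
6 | 2-(tert-butyldimethylsilyl)-1,3-dithiane | CC(C)(C)[Si](C)(C)C1SCCCS1 | starting material
7 | benzyl chloroformate | O=C(Cl)OCc1ccccc1 | starting material
8 | 2-lithio-2-(tert-butyldimethylsilyl)-1,3-dithiane | [Li]C1([Si](C)(C)C(C)(C)C)SCCCS1 | intermediate (not isolated)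
9 | lithium (S)-1-[2-(tert-butyldimethylsilyl)-1,3-dithian-2-yl]-3-(2-methyl-1,3-dithian-2-yl)propan-2-olate | CC1(C[C@H]([O-])CC2([Si](C)(C)C(C)(C)C)SCCCS2)SCCCS1.[Li+] | intermediate (not isolated)
10 | 2-lithio-2-[2-(tert-butyldimethylsilyloxy)-3-(2-methyl-1,3-dithian-2-yl)propyl]-1,3-dithiane (carbinol carbon arranged in space as in 11) | CC1(C[C@H](O[Si](C)(C)C(C)(C)C)CC2([Li])SCCCS2)SCCCS1 | intermediate (not isolated)
11 | benzyl 2-[(S)-2-(tert-butyldimethylsilyloxy)-3-(2-methyl-1,3-dithian-2-yl)propyl]-1,3-dithiane-2-carboxylate | CC1(C[C@H](O[Si](C)(C)C(C)(C)C)CC2(C(=O)OCc3ccccc3)SCCCS2)SCCCS1 | intermediate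
12 | benzyl (S)-4-(tert-butyldimethylsilyloxy)-2,6-dioxoheptanoate | CC(=O)C[C@H](O[Si](C)(C)C(C)(C)C)CC(=O)C(=O)OCc1ccccc1 | intermediate
13 | benzyl (5R)-5-(tert-butyldimethylsilyloxy)-1-hydroxy-3-oxocyclohexane-1-carboxylate, both C1 epimers | O=C(OCc1ccccc1)C1(O)CC(=O)C[C@H](O[Si](C)(C)C(C)(C)C)C1 | intermediate
14 | benzyl (5R)-5-(tert-butyldimethylsilyloxy)-1-(methanesulfonyloxy)-3-oxocyclohexane-1-carboxylate, both C1 epimers | O=C(OCc1ccccc1)C1(OS(C)(=O)=O)CC(=O)C[C@H](O[Si](C)(C)C(C)(C)C)C1 | intermediate (not isolated)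
15 | benzyl (R)-5-(tert-butyldimethylsilyloxy)-3-oxocyclohex-1-ene-1-carboxylate | O=C(OCc1ccccc1)C1=CC(=O)C[C@H](O[Si](C)(C)C(C)(C)C)C1 | intermediate
16 | lithium enolate of 15 at C3–C4 (lithium (R)-5-benzyloxycarbonyl-3-(tert-butyldimethylsilyloxy)cyclohexa-1,5-dien-1-olate) | [Li]OC1=C[C@H](O[Si](C)(C)C(C)(C)C)CC(C(=O)OCc2ccccc2)=C1 | intermediate (not isolated)
17 | benzyl (R)-5-(tert-butyldimethylsilyloxy)-3-(trimethylsilyloxy)cyclohexa-1,3-diene-1-carboxylate | O=C(OCc1ccccc1)C1=CC(O[Si](C)(C)C)=C[C@H](O[Si](C)(C)C(C)(C)C)C1 | intermediate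
18 | dioxygen | O=O | starting material
19 | benzyl (1R,4S,8R)-8-(tert-butyldimethylsilyloxy)-5-(trimethylsilyloxy)-2,3-dioxabicyclo[2.2.2]oct-5-ene-1-carboxylate | CC(C)(C)[Si](C)(C)O[C@@H]1C[C@]2(OO[C@@H]1C(O[Si](C)(C)C)=C2)C(=O)OCc1ccccc1 | intermediate
20 | benzyl (1R,4S,5R)-5-(tert-butyldimethylsilyloxy)-1,4-dihydroxy-3-(trimethylsilyloxy)cyclohex-2-ene-1-carboxylate | CC(C)(C)[Si](C)(C)O[C@@H]1C[C@](O)(C(=O)OCc2ccccc2)C=C(O[Si](C)(C)C)[C@H]1O | intermediate (not isolated)
21 | benzyl (1R,4S,5R)-5-(tert-butyldimethylsilyloxy)-1,4-dihydroxy-3-oxocyclohexane-1-carboxylate | CC(C)(C)[Si](C)(C)O[C@@H]1C[C@](O)(C(=O)OCc2ccccc2)CC(=O)[C@H]1O | intermediate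
22 | 3,4,5-tris(benzyloxy)benzoyl chloride | O=C(Cl)c1cc(OCc2ccccc2)c(OCc2ccccc2)c(OCc2ccccc2)c1 | starting material
23 | benzyl (1R,4S,5R)-5-(tert-butyldimethylsilyloxy)-1-hydroxy-3-oxo-4-[3,4,5-tris(benzyloxy)benzoyloxy]cyclohexane-1-carboxylate | CC(C)(C)[Si](C)(C)O[C@@H]1C[C@](O)(C(=O)OCc2ccccc2)CC(=O)[C@H]1OC(=O)c1cc(OCc2ccccc2)c(OCc2ccccc2)c(OCc2ccccc2)c1 | intermediate
24 | benzyl (1S,3R,4R,5R)-5-(tert-butyldimethylsilyloxy)-1,3-dihydroxy-4-[3,4,5-tris(benzyloxy)benzoyloxy]cyclohexane-1-carboxylate | CC(C)(C)[Si](C)(C)O[C@@H]1C[C@](O)(C(=O)OCc2ccccc2)C[C@@H](O)[C@H]1OC(=O)c1cc(OCc2ccccc2)c(OCc2ccccc2)c(OCc2ccccc2)c1 | intermediate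
25 | benzyl (1S,3R,4R,5R)-5-(tert-butyldimethylsilyloxy)-1-hydroxy-3,4-bis[3,4,5-tris(benzyloxy)benzoyloxy]cyclohexane-1-carboxylate | CC(C)(C)[Si](C)(C)O[C@@H]1C[C@](O)(C(=O)OCc2ccccc2)C[C@@H](OC(=O)c2cc(OCc3ccccc3)c(OCc3ccccc3)c(OCc3ccccc3)c2)[C@H]1OC(=O)c1cc(OCc2ccccc2)c(OCc2ccccc2)c(OCc2ccccc2)c1 | intermediate
26 | benzyl (1R,3R,4S,5R)-1,5-dihydroxy-3,4-bis[3,4,5-tris(benzyloxy)benzoyloxy]cyclohexane-1-carboxylate | O[C@@H]1C[C@](O)(C(=O)OCc2ccccc2)C[C@@H](OC(=O)c2cc(OCc3ccccc3)c(OCc3ccccc3)c(OCc3ccccc3)c2)[C@H]1OC(=O)c1cc(OCc2ccccc2)c(OCc2ccccc2)c(OCc2ccccc2)c1 | intermediate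
27 | benzyl 3,4,5-tris-O-[3,4,5-tris(benzyloxy)benzoyl]-(−)-quinate (1-OH free) | O=C(O[C@@H]1C[C@](O)(C(=O)OCc2ccccc2)C[C@@H](OC(=O)c2cc(OCc3ccccc3)c(OCc3ccccc3)c(OCc3ccccc3)c2)[C@H]1OC(=O)c1cc(OCc2ccccc2)c(OCc2ccccc2)c(OCc2ccccc2)c1)c1cc(OCc2ccccc2)c(OCc2ccccc2)c(OCc2ccccc2)c1 | intermediate
28 | 3,4,5-tri-O-galloyl-(−)-quinic acid | O=C(O[C@@H]1C[C@](O)(C(=O)O)C[C@@H](OC(=O)c2cc(O)c(O)c(O)c2)[C@H]1OC(=O)c1cc(O)c(O)c(O)c1)c1cc(O)c(O)c(O)c1 | target

**Count and risks**

Total steps: 14. Longest linear sequence: 14 steps (1 → 28).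

**Step 7.** Singlet oxygen may attack C4 alone with silyl transfer (an ene-type path that leaves C1 unoxygenated), may add too slowly at the ester-bearing terminus, or may add to both faces. The fallback sets out from 17 and comes back at 21, installing the two oxygens one at a time. Rubottom oxidation (dimethyldioxirane, acetone/CH2Cl2, −78 °C) should epoxidise the enol ether anti to the C5 silyloxy group to give the silyloxy oxirane F1. Citric acid in MeOH should open it to the 4-hydroxy enone F2, with O4 already trans to O5. Mukaiyama hydration (Mn(dpm)3 cat., dpm = dipivaloylmethanate, PhSiH3, O2, i-PrOH, 0 °C) should then deliver hydrogen to C2 and oxygen to the tertiary, ester-stabilised C1 radical. Axial capture with the ester equatorial is expected to favour the C1 hydroperoxide F3, which P(OEt)3 reduces to 21.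

**Step 6.** The C4 enolate may expel the C5 silyloxy group and aromatise to the 3-hydroxybenzoate, or deprotonation may occur at C6 and give the linear dienol ether. The fallback sets out from 15 and comes back at 27; it takes the leaving group out of play by carrying O5 as an oxide. HF·pyridine in THF should give the hydroxy enone F4. LiN(i-Pr)2 (2.2 equiv, THF, −78 °C) should form the dilithium alkoxide enolate F5, in which O5 cannot leave and the O–Li directs deprotonation to C4, and Me3SiCl should then give the bis(trimethylsilyl) diene F6. Photooxygenation as in step 7 should give the endoperoxide F7. Thiourea in MeOH followed by AcOH should give, through the diol silyl enol ether F8, benzyl 3-dehydroquinate F9. LiBH(s-Bu)3 at −78 °C should reduce F9 to benzyl (−)-quinate F10, whose three secondary hydroxyls are esterified together with 22 (3.5 equiv, pyridine, DMAP, CH2Cl2) to give 27.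

**Step 9.** Under the acylation conditions the β-hydroxy ketone may enolise and lose the C1 hydroxyl or the C5 silyloxy group, or the ketone may be acylated at its enol oxygen. The fallback sets out from 21 and comes back at 25; it reduces before it esterifies, so that no ketone meets an amine base. LiBH(s-Bu)3 (3.5 equiv, THF, −78 °C) should reduce 21 from the equatorial side to benzyl 5-O-(tert-butyldimethylsilyl)quinate F11. Its two secondary hydroxyls, O3 and O4, are then esterified together with 22 (2.5 equiv, pyridine, DMAP, CH2Cl2) to give 25.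

**Further compounds**

F1 | step 7 | 3,4-epoxide of 17, oxirane oxygen trans to the C5 silyloxy group: benzyl (5R)-5-(tert-butyldimethylsilyloxy)-3,4-epoxy-3-(trimethylsilyloxy)cyclohex-1-ene-1-carboxylate | O=C(OCc1ccccc1)C1=C[C@@]2(O[Si](C)(C)C)O[C@H]2[C@H](O[Si](C)(C)C(C)(C)C)C1
F2 | step 7 | benzyl (4S,5R)-5-(tert-butyldimethylsilyloxy)-4-hydroxy-3-oxocyclohex-1-ene-1-carboxylate | O=C(OCc1ccccc1)C1=CC(=O)[C@@H](O)[C@H](O[Si](C)(C)C(C)(C)C)C1
F3 | step 7 | benzyl (1R,4S,5R)-5-(tert-butyldimethylsilyloxy)-1-hydroperoxy-4-hydroxy-3-oxocyclohexane-1-carboxylate | CC(C)(C)[Si](C)(C)O[C@@H]1C[C@](OO)(C(=O)OCc2ccccc2)CC(=O)[C@H]1O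
F4 | step 6 | benzyl (R)-5-hydroxy-3-oxocyclohex-1-ene-1-carboxylate | O=C(OCc1ccccc1)C1=CC(=O)C[C@H](O)C1
F5 | step 6 | dilithium alkoxide enolate of F4 (O5–Li and C3–C4 enolate) | [Li]OC1=C[C@H](O[Li])CC(C(=O)OCc2ccccc2)=C1
F6 | step 6 | benzyl (R)-3,5-bis(trimethylsilyloxy)cyclohexa-1,3-diene-1-carboxylate | O=C(OCc1ccccc1)C1=CC(O[Si](C)(C)C)=C[C@H](O[Si](C)(C)C)C1
F7 | step 6 | benzyl (1R,4S,8R)-5,8-bis(trimethylsilyloxy)-2,3-dioxabicyclo[2.2.2]oct-5-ene-1-carboxylate | C[Si](C)(C)O[C@@H]1C[C@]2(OO[C@@H]1C(O[Si](C)(C)C)=C2)C(=O)OCc1ccccc1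
F8 | step 6 | benzyl (1R,4S,5R)-1,4-dihydroxy-3,5-bis(trimethylsilyloxy)cyclohex-2-ene-1-carboxylate | C[Si](C)(C)O[C@@H]1C[C@](O)(C(=O)OCc2ccccc2)C=C(O[Si](C)(C)C)[C@H]1O
F9 | step 6 | benzyl (1R,4S,5R)-1,4,5-trihydroxy-3-oxocyclohexane-1-carboxylate (benzyl 3-dehydroquinate) | O[C@@H]1C[C@](O)(C(=O)OCc2ccccc2)CC(=O)[C@H]1O
F10 | step 6 | benzyl (−)-quinate (1-, 3- and 4-OH on one face, 5-OH on the other) | O[C@@H]1C[C@](O)(C(=O)OCc2ccccc2)C[C@@H](O)[C@H]1O
F11 | step 9 | benzyl (1S,3R,4R,5R)-5-(tert-butyldimethylsilyloxy)-1,3,4-trihydroxycyclohexane-1-carboxylate (benzyl 5-O-TBS-quinate) | CC(C)(C)[Si](C)(C)O[C@@H]1C[C@](O)(C(=O)OCc2ccccc2)C[C@@H](O)[C@H]1O
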